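(The constants used here are assumed; the flask was simulated.)

Reckon first what share of the charge the side step takes in the time the catalyst needs to turn that charge over.

all flasks: reagent 37.8 mM (in portions, 4); free catalyst 48 µM; time 25 min

| run | substrate | remark |
|---|---|---|
| epsilon | 2.5 mM | the portions of reagent follow each other after 25 s, the first at the start |
| delta | 5.0 mM | the portions of reagent follow each other after 25 s, the first at the start |
| gamma | 10 mM | the portions of reagent follow each other after 25 s, the first at the start |
| eta | 20 mM | the portions of reagent follow each other after 25 s, the first at the start |
| zeta | 40 mM | the portions of reagent follow each other after 25 s, the first at the start |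

    substrate + free catalyst → catalyst intermediate A (k1 = 600 M⁻¹ s⁻¹)
    reagent + catalyst intermediate A ⇌ catalyst intermediate B (K2 = 53 M⁻¹, k2 = 2800 M⁻¹ s⁻¹)
    catalyst intermediate B → by-product + catalyst intermediate C (k3 = 0.59 s⁻¹)
    catalyst intermediate C → free catalyst + target (k4 = 1.3 s⁻¹)
    free catalyst + target ⇌ idle complex, settled at all times (K5 = 760 M⁻¹)
    substrate + target → side product (k6 = 0.12 M⁻¹ s⁻¹)

- a species is counted by the substrate in it: one side product counts as two
- amounts and yields of target count idle complex too
- the concentration of target that is asked is that of its free form alone
- "hardly changes" means that all values lie within two and a half points (for a concentration: within two and a half percent of the largest)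
- run time (epsilon): 25 min

- [target] (only what is free in solution) at the end for epsilon, delta, gamma, eta, zeta, in this order
- how the row runs (falls all the way / falls, then rises / hardly changes / rises, then falls / rises all the way)

The reagent comes in portions, but the last is in after 75.0 s, so I count its whole charge as present and test that below. I take the round as steady. Each turnover then costs the catalyst a time D: 3.32 s for the reagent step and the two first-order steps, plus the wait for substrate, stretched by catalyst sitting as idle complex.

Now I replace the curves by their means. In epsilon, I let substrate fall and target rise on straight lines, so I set both at half the charge. That gives D = 5.92 s, and the charge takes τ = 5.14 min, far longer than the feeding.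

The product of two such lines averages the charge squared over 6, and side product counts two. So the side share σ, the fraction of the charge ending as side product, is the side constant times charge times τ, over 3. For epsilon, σ = 3.08%, which leaves 2.42 mM of target, idle complex counted. The wait for substrate grows towards the end, so I expect this σ for epsilon to come out low.

For gamma, σ = 41.0%, leaving 5.90 mM. For eta, τ = 33.0 min overruns the 25 min, and σ passes one. My lines stop there, but I commit to a row that rises, then falls.

The forecast gives 2.37 mM, 4.32 mM, 6.9 mM, 8.3 mM and 5.6 mM, a row that rises, then falls, and says of zeta that the “side reaction dominates”.

The flask gives 2.37 mM, 4.38 mM, 6.93 mM, 8.31 mM and 5.55 mM: it rises, then falls, turning at a charge of 19 mM.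

My σ for epsilon is lower than the 3.78% of side product in the flask. Carried to delta, it gives 10.9% against 11.6%. In gamma the lines part from the flask, 41.0% against 29.9%. The largest single effect on zeta is the side step: zeta ends at 5.55 mM of free target with it and at 17.5 mM without it.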